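## Retrosynthetic overview

- Pieces: acetylacetone 1 + aldehyde 2 (→ arylidene 3); chiral sulfide 4 + benzyl bromide 5 (→ sulfonium salt 6); ester 7.
- Key disconnection, both rings of the dihydrobenzofuran core in one flask: the dihydrofuran is a [4+1] of 3 with ylide 8 from 6 (C2–C3 and O1–C2 bonds, gives 9). The benzene ring is the masked 1,3,5-triketone 10 from 9 + 7 (C5–C6 Claisen, then C6–C7 aldol aromatisation), giving phenol 11.
- Ring order: dihydrofuran first (sets C2 and C3, trans), resorcinol ring second.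
- Last: O-debenzylation of 11 to target 12.

Assumption: (1R,4R,5R)-isothiocineole 4 is bought (otherwise one step from (R)-limonene and sulfur) and its sense of induction is taken by analogy with its aldehyde epoxidations; if the antipode forms, the mirror-image sulfide from (S)-limonene is used with nothing else changed.

## Route

Step 1
Reactants: 1 acetylacetone (pentane-2,4-dione); 2 3,5-bis(benzyloxy)benzaldehyde
Product: 3 3-[3,5-bis(benzyloxy)benzylidene]pentane-2,4-dione
Conditions: piperidine (cat.), AcOH (cat.), toluene, reflux, Dean–Stark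
Reagents that add atoms: none
Why: Knoevenagel condensation of the symmetric 1,3-diketone with the aryl aldehyde under piperidinium acetate catalysis with azeotropic removal of water; the two acetyl groups are identical, so there is no alkene isomer and no stereocentre.

Step 2
Reactants: 4 (1R,4R,5R)-isothiocineole; 5 4-(benzyloxy)benzyl bromide
Product: 6 (1R,4R,5R)-6-[4-(benzyloxy)benzyl]-4,7,7-trimethyl-6-thioniabicyclo[3.2.1]octane tetrafluoroborate (benzyl on the exo face of sulfur, one diastereomer)
Conditions: NaBF4, CH2Cl2–H2O, 25 °C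
Reagents that add atoms: sodium tetrafluoroborate, [Na+].F[B-](F)(F)F
Why: SN2 S-alkylation of the thioether by the electron-rich benzylic bromide, made irreversible by exchange of bromide for non-nucleophilic tetrafluoroborate; the benzyl group enters on the less hindered exo lone pair, so sulfur becomes a single new stereocentre.

Step 3
Reactants: 3 3-[3,5-bis(benzyloxy)benzylidene]pentane-2,4-dione; 6 the sulfonium tetrafluoroborate; 7 methyl 3-(4-hydroxyphenyl)propanoate
Product: 11 (2S,3S)-2-[4-(benzyloxy)phenyl]-3-[3,5-bis(benzyloxy)phenyl]-6-[2-(4-hydroxyphenyl)ethyl]-2,3-dihydro-1-benzofuran-4-ol, via sulfonium ylide 8 (not isolated), via acetyl dihydrofuran 9 (not isolated), via dihydrofuranyl 1,3-diketone 10 (not isolated)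
Conditions: 6, KOtBu, THF, −78 °C; add 3, −78 to 0 °C; then KOtBu (excess), 7, 0 to 25 °C; then H2O–MeOH, 50 °C; then 2 M HCl, 50 °C
Reagents that add atoms: none
Why: Proposed new method: benzylide 8 adds to the doubly activated alkene of 3 and the diketone enolate closes by invertive 5-exo-tet O-alkylation with loss of 4 to give trans-dihydrofuran 9 (closest known reaction: chiral sulfonium-ylide [4+1] annulation of alkylidene 1,3-diketones; the sulfide fixes the face of attack and hence C3, the invertive closure fixes C2, and any cis isomer or cyclopropane is funnelled to trans in the final acid stage through the 4-benzyloxybenzyl cation without touching C3), then Claisen condensation of an acetyl or 2-methyl terminus of 9 with ester 7 gives the masked 1,3,5-triketone 10, which aromatises in aqueous base by intramolecular aldol condensation as a polyketide triketone gives a resorcinol (either acylation site leads to the same ring), so the furan and the benzene ring are both built from acyclic pieces in one flask.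

Step 4
Reactants: 11 the tri-O-benzyl phenol
Product: 12 (2S,3S)-3-(3,5-dihydroxyphenyl)-2-(4-hydroxyphenyl)-6-[2-(4-hydroxyphenyl)ethyl]-2,3-dihydro-1-benzofuran-4-ol (target)
Conditions: H2 (1 atm), Pd/C, EtOAc–MeOH, 25 °C
Reagents that add atoms: none
Why: Heterogeneous hydrogenolysis of the three aryl benzyl ethers over palladium metal; the molecule has no alkene, both stereocentres are spectators, and the cyclic benzylic C2–O bond cleaves much more slowly than O-benzyl groups if the reaction is stopped at full debenzylation.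

## Compound list

1 | acetylacetone (pentane-2,4-dione) | CC(=O)CC(C)=O | starting material
2 | 3,5-bis(benzyloxy)benzaldehyde | O=Cc1cc(OCc2ccccc2)cc(OCc2ccccc2)c1 | starting material
3 | 3-[3,5-bis(benzyloxy)benzylidene]pentane-2,4-dione | CC(=O)C(=Cc1cc(OCc2ccccc2)cc(OCc2ccccc2)c1)C(C)=O | intermediate
4 | (1R,4R,5R)-isothiocineole [(1R,4R,5R)-4,7,7-trimethyl-6-thiabicyclo[3.2.1]octane] | C[C@@H]1CC[C@@H]2C[C@H]1SC2(C)C | starting material
5 | 4-(benzyloxy)benzyl bromide | BrCc1ccc(OCc2ccccc2)cc1 | starting material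
6 | (1R,4R,5R)-6-[4-(benzyloxy)benzyl]-4,7,7-trimethyl-6-thioniabicyclo[3.2.1]octane tetrafluoroborate (exo S-benzyl) | C[C@@H]1CC[C@@H]2C[C@H]1[S@@+](Cc1ccc(OCc3ccccc3)cc1)C2(C)C.F[B-](F)(F)F | intermediate
7 | methyl 3-(4-hydroxyphenyl)propanoate | COC(=O)CCc1ccc(O)cc1 | starting material
8 | sulfonium 4-(benzyloxy)benzylide derived from 6 | C[C@@H]1CC[C@@H]2C[C@H]1[S@@+]([CH-]c1ccc(OCc3ccccc3)cc1)C2(C)C | intermediate (not isolated)
9 | 1-[(4S,5S)-5-[4-(benzyloxy)phenyl]-4-[3,5-bis(benzyloxy)phenyl]-2-methyl-4,5-dihydrofuran-3-yl]ethan-1-one (trans) | CC(=O)C1=C(C)O[C@H](c2ccc(OCc3ccccc3)cc2)[C@H]1c1cc(OCc2ccccc2)cc(OCc2ccccc2)c1 | intermediate (not isolated)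
10 | 1-[(4S,5S)-5-[4-(benzyloxy)phenyl]-4-[3,5-bis(benzyloxy)phenyl]-2-methyl-4,5-dihydrofuran-3-yl]-5-(4-hydroxyphenyl)pentane-1,3-dione | O=C(CCc1ccc(O)cc1)CC(=O)C1=C(C)O[C@H](c2ccc(OCc3ccccc3)cc2)[C@H]1c1cc(OCc2ccccc2)cc(OCc2ccccc2)c1 | intermediate (not isolated)
11 | (2S,3S)-2-[4-(benzyloxy)phenyl]-3-[3,5-bis(benzyloxy)phenyl]-6-[2-(4-hydroxyphenyl)ethyl]-2,3-dihydro-1-benzofuran-4-ol | Oc1ccc(CCc2cc(O)c3c(c2)O[C@H](c2ccc(OCc4ccccc4)cc2)[C@H]3c2cc(OCc4ccccc4)cc(OCc4ccccc4)c2)cc1 | intermediate
12 | (2S,3S)-3-(3,5-dihydroxyphenyl)-2-(4-hydroxyphenyl)-6-[2-(4-hydroxyphenyl)ethyl]-2,3-dihydro-1-benzofuran-4-ol (CNP0315602.1) | Oc1ccc(CCc2cc(O)c3c(c2)O[C@H](c2ccc(O)cc2)[C@H]3c2cc(O)cc(O)c2)cc1 | target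

## Step count and risks

Total steps: 4. Longest linear sequence: 3 (steps 1, 3, 4).

Most likely to fail, in this order: step 3, step 4, step 2.

Step 3. The risks are modest enantio- or diastereoselectivity in the ylide annulation and an inefficient acylation–aromatisation in the same flask. The fallback gives up reagent control and resolves. It sets out from 3, 5 and 7. Tetrahydrothiophene is alkylated with 5 (NaBF4) to the achiral salt 1-[4-(benzyloxy)benzyl]thiolan-1-ium tetrafluoroborate F1. With KOtBu this gives the achiral thiolanium benzylide F2, which is taken through the same one-flask sequence with 3 and 7 by way of racemic trans acetyl dihydrofuran F3 and racemic diketone F4 to the racemic trans phenol F5. The enantiomers of F5 are separated by preparative chiral supercritical-fluid chromatography on a polysaccharide carbamate phase, and the (2S,3S) fraction is 11, where the fallback comes back to the route.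

Step 4. The risk is reductive opening of the cyclic benzylic C2–O bond. The fallback sets out from 11 and replaces hydrogenolysis by Lewis-acid dealkylation: BCl3 with pentamethylbenzene as benzyl-cation trap, CH2Cl2, −78 °C. It comes back directly at 12 and makes no new compound (F0). Because the trans ring is the thermodynamic one, any reversible ionisation at C2 returns the same diastereomer.

Step 2. The electron-rich benzylsulfonium salt forms reversibly and may not be isolable pure. The fallback does not isolate a salt and uses the sulfide catalytically. It sets out from 3, 4 and 5: 4 (20 mol %), 5 and K2CO3 in MeCN at 25 °C in the presence of 3. The sulfonium bromide F6 forms in the flask, is deprotonated to 8 and annulates 3, regenerating 4. The fallback comes back at 9, which is then carried through the acylation–aromatisation half of step 3 to 11.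

## Further compounds

F1 | step 3 | 1-[4-(benzyloxy)benzyl]thiolan-1-ium tetrafluoroborate | c1ccccc1COc1ccc(C[S+]2CCCC2)cc1.F[B-](F)(F)F
F2 | step 3 | thiolanium 4-(benzyloxy)benzylide | c1ccccc1COc1ccc([CH-][S+]2CCCC2)cc1
F3 | step 3 | racemic trans-1-[5-[4-(benzyloxy)phenyl]-4-[3,5-bis(benzyloxy)phenyl]-2-methyl-4,5-dihydrofuran-3-yl]ethan-1-one | CC(=O)C1=C(C)O[C@H](c2ccc(OCc3ccccc3)cc2)[C@H]1c1cc(OCc2ccccc2)cc(OCc2ccccc2)c1.CC(=O)C1=C(C)O[C@@H](c2ccc(OCc3ccccc3)cc2)[C@@H]1c1cc(OCc2ccccc2)cc(OCc2ccccc2)c1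
F4 | step 3 | racemic trans-1-[5-[4-(benzyloxy)phenyl]-4-[3,5-bis(benzyloxy)phenyl]-2-methyl-4,5-dihydrofuran-3-yl]-5-(4-hydroxyphenyl)pentane-1,3-dione | O=C(CCc1ccc(O)cc1)CC(=O)C1=C(C)O[C@H](c2ccc(OCc3ccccc3)cc2)[C@H]1c1cc(OCc2ccccc2)cc(OCc2ccccc2)c1.O=C(CCc1ccc(O)cc1)CC(=O)C1=C(C)O[C@@H](c2ccc(OCc3ccccc3)cc2)[C@@H]1c1cc(OCc2ccccc2)cc(OCc2ccccc2)c1
F5 | step 3 | racemic trans-2-[4-(benzyloxy)phenyl]-3-[3,5-bis(benzyloxy)phenyl]-6-[2-(4-hydroxyphenyl)ethyl]-2,3-dihydro-1-benzofuran-4-ol | Oc1ccc(CCc2cc(O)c3c(c2)O[C@H](c2ccc(OCc4ccccc4)cc2)[C@H]3c2cc(OCc4ccccc4)cc(OCc4ccccc4)c2)cc1.Oc1ccc(CCc2cc(O)c3c(c2)O[C@@H](c2ccc(OCc4ccccc4)cc2)[C@@H]3c2cc(OCc4ccccc4)cc(OCc4ccccc4)c2)cc1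
F0 | step 4 | none | none
F6 | step 2 | (1R,4R,5R)-6-[4-(benzyloxy)benzyl]-4,7,7-trimethyl-6-thioniabicyclo[3.2.1]octane bromide (exo S-benzyl) | C[C@@H]1CC[C@@H]2C[C@H]1[S@@+](Cc1ccc(OCc3ccccc3)cc1)C2(C)C.[Br-]
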